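**Plan**

- Locants (daucane): C1 quaternary fusion carbon with methyl C15; C2, C3; C4 isopropyl carbinol; C5 fusion CH; C6 ester carbon; C7; C8 (methyl C14) and C9 epoxide; C10 carbinol. β is the face of C15, α the face of H5.
- Enabling feature: C5 is the only seven-ring atom that also ends the C2–C3–C4 chain. The other six ring atoms (C1, C6–C10, with C14 on C8 para to C1) are the carbons of a p-tolyl ring carrying that chain, so C5 can be inserted as a carbene between C1 and C6.
- Cuts, in retrosynthetic order: epoxide oxygen at C8/C9; C10–O (with the C8=C9 alkene traced back to a C9 enone); the angelate C–O bond; the C6 and C9 oxygens (back to a C6–C9 diene); C4–isopropyl; C1–C15; last C5–C1 and C5–C6.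
- Forward: the tolyl diazoketone closes both rings at once (step 3). C15 enters by directed cyclopropanation and reductive opening, the isopropyl group by organocerium addition. The diene is then oxygenated with singlet oxygen, C10 is hydroxylated through the C9 ketone, and the alkene is transposed and epoxidised.
- Stereochemistry: an oxazaborolidine reduction sets C4 as a temporary centre that steers the cyclopropanation and so fixes C1. C5, C4, C6 and C10 are then set anti to the angular methyl, and C8/C9 by the C10 hydroxyl.

Key step: step 3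

Assumption: in step 2 the silyl group is taken to leave as Me3SiCl inside the flask; metal-bound transients (rhodium carbenoid, zinc and cerium alkoxides, samarium ketyl and enolate) are treated as forms of the numbered compounds and appear only in the Why lines.

**Route**

Step 1
Reactants: 1 3-(4-methylphenyl)propanoic acid
Product: 2 3-(4-methylphenyl)propanoyl chloride
Conditions: (COCl)2, cat. DMF, CH2Cl2, 0 °C to rt
Reagents that add atoms: oxalyl chloride, ClC(=O)C(=O)Cl
Why: Acyl chloride formation under chloroiminium catalysis should be clean for an unfunctionalised arylpropanoic acid and leaves only gases, so the crude chloride can be used after evaporation.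

Step 2
Reactants: 2 3-(4-methylphenyl)propanoyl chloride; 3 (trimethylsilyl)diazomethane
Product: 4 1-diazo-4-(4-methylphenyl)butan-2-one
Conditions: Me3SiCHN2 (2 equiv), THF/MeCN 1:1, 0 °C to rt
Reagents that add atoms: none
Why: C-Acylation of the nucleophilic diazo carbon (Arndt–Eistert-type diazoketone synthesis in its silyldiazomethane form) followed by loss of the silyl group to chloride should give the terminal diazoketone without handling diazomethane.

Step 3
Reactants: 4 1-diazo-4-(4-methylphenyl)butan-2-one
Product: 7 6-methyl-3,4-dihydroazulen-1(2H)-one, via norcaradiene 5 (not isolated), via kinetic cycloheptatrienone 6 (not isolated)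
Conditions: Rh2(OAc)4 (1 mol %), CH2Cl2, reflux, slow addition of 4 at high dilution; then Et3N, rt
Reagents that add atoms: none
Why: Rh2(OAc)4 expels N2 from 4 to give an electrophilic rhodium keto-carbenoid at C5, which adds to the ipso–ortho π bond of the tolyl ring (intramolecular Buchner reaction, the arene counterpart of a carbenoid cyclopropanation) and forms C5–C1 and C5–C6 in norcaradiene 5. The five-membered ring closes in this [2+1] addition because the C2–C3–C4 tether reaches only the ipso/ortho bond, and the seven-membered ring arises by thermal disrotatory 6π electrocyclic opening of the C1–C6 bond of 5 to cycloheptatriene 6. Triethylamine then moves the acidic C5 hydrogen to C10 through the extended enolate and gives the conjugated trienone 7. No stereocentre survives: the centres of 5 and 6 form as racemates under the achiral catalyst and become sp2 in 7, so absolute configuration is introduced in step 4. The step needs chemoselectivity for arene addition over acid-promoted drift of 5 to a 2-tetralone and over carbene dimerisation, which the moderately electrophilic acetate catalyst, the non-coordinating solvent and slow addition should secure; benzylic C–H insertion does not compete because it would close a four-membered ring. Regioselectivity is not in question, since the two ortho positions are equivalent and the para methyl necessarily ends on C8.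

Step 4
Reactants: 7 6-methyl-3,4-dihydroazulen-1(2H)-one
Product: 8 (1S)-6-methyl-1,2,3,4-tetrahydroazulen-1-ol
Conditions: (R)-Me-CBS oxazaborolidine [(R)-1-methyl-3,3-diphenyltetrahydro-1H,3H-pyrrolo[1,2-c][1,3,2]oxazaborole] (20 mol %), catecholborane (1.5 equiv), toluene, −78 °C
Reagents that add atoms: none
Why: Corey–Bakshi–Shibata reduction, in which the fully substituted alkenyl arm C5 acts as the large group and the C3 methylene as the small one, so the (R)-catalyst should give the (S)-carbinol at C4 (hydroxyl β), while catecholborane at low temperature does not hydroborate the triene.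

Step 5
Reactants: 8 (1S)-6-methyl-1,2,3,4-tetrahydroazulen-1-ol
Product: 9 cyclopropyl carbinol (C15 methylene bridging C1 and C5 on the β face)
Conditions: Et2Zn (2.2 equiv), CH2I2 (2.2 equiv), CH2Cl2, −20 to 0 °C
Reagents that add atoms: diiodomethane, ICI
Why: Hydroxyl-directed Simmons–Smith cyclopropanation: the zinc alkoxide should deliver the methylene to the adjacent tetrasubstituted C1=C5 bond, the only allylic and the most electron-rich alkene, on the face of the C4 oxygen, so C1 (R) and C5 (S) follow from C4.

Step 6
Reactants: 9 cyclopropyl carbinol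
Product: 10 cyclopropyl ketone (C4 ketone; 1R,5S)
Conditions: Dess–Martin periodinane, NaHCO3, CH2Cl2, 0 °C to rt
Reagents that add atoms: none
Why: Dess–Martin oxidation under buffered, non-acidic conditions should avoid cyclopropylcarbinyl cation rearrangement and removes the now redundant C4 centre while C1 and C5 stay fixed.

Step 7
Reactants: 10 cyclopropyl ketone
Product: 11 (3aR,8aR)-3a,6-dimethyl-3,3a,4,8a-tetrahydroazulen-1(2H)-one
Conditions: SmI2 (2.5 equiv), HMPA, t-BuOH (2 equiv), THF, −78 °C; AcOH/THF quench at −78 °C
Reagents that add atoms: none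
Why: Reductive ring opening of a cyclopropyl ketone: the ketyl should cleave the exocyclic C5–C15 bond, the only one aligned with the ketyl and diene π systems (the C1–C5 fusion bond lies in their nodal plane), a second electron and a proton turn C15 into the angular methyl, and the samarium trienolate is protonated kinetically at its α-carbon C5 anti to that methyl, which sets the trans fusion (5R) and leaves the diene, inert to SmI2, at C6–C9.

Step 8
Reactants: 11 (3aR,8aR)-3a,6-dimethyl-3,3a,4,8a-tetrahydroazulen-1(2H)-one
Product: 12 (1R,4R,5R)-dauca-6,8-dien-4-ol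
Conditions: i-PrMgCl, CeCl3 (anhydrous), THF, −78 to 0 °C
Reagents that add atoms: isopropylmagnesium chloride, CC(C)[Mg]Cl
Why: 1,2-Addition of the weakly basic organocerium reagent should outrun enolisation of the doubly activated C5 hydrogen and β-hydride reduction, and the nucleophile enters from the α face because the β face of the cyclopentanone is screened by the 1,3-related angular methyl, which places the hydroxyl β (4R).

Step 9
Reactants: 12 (1R,4R,5R)-dauca-6,8-dien-4-ol
Product: 14 4β,6α-dihydroxydauc-7-en-9-one, via 6α,9α-endoperoxide 13 (not isolated)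
Conditions: O2, visible light, 5,10,15,20-tetraphenylporphyrin (cat.), CH2Cl2, −30 °C; then Et3N, 0 °C to rt
Reagents that add atoms: oxygen, O=O
Why: Singlet oxygen should add across the s-cis C6–C9 diene in a [4+2] cycloaddition from the α face, where C5 presents only its hydrogen, and the amine then effects a Kornblum–DeLaMare rearrangement by removing the more accessible bridgehead hydrogen at C9 (next to the C10 methylene) rather than that at C6 (next to the branched C5), giving the C9 ketone and the 6α-hydroxyl (6S).

Step 10
Reactants: 14 4β,6α-dihydroxydauc-7-en-9-one; 15 angelic acid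
Product: 17 6α-angeloyloxy-4β-hydroxydauc-7-en-9-one, via mixed anhydride 16 (not isolated)
Conditions: 15, 2,4,6-trichlorobenzoyl chloride, Et3N, toluene, rt; then 14, 80 °C
Reagents that add atoms: none
Why: Yamaguchi esterification through the mixed anhydride without a nucleophilic pyridine catalyst should acylate the only secondary hydroxyl (C6), leave the tertiary C4 hydroxyl untouched and transfer the Z-acid without isomerisation to the tiglate.

Step 11
Reactants: 17 6α-angeloyloxy-4β-hydroxydauc-7-en-9-one
Product: 18 6α-angeloyloxy-4β,9-bis(trimethylsilyloxy)dauca-7,9-diene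
Conditions: Me3SiOTf (3 equiv), Et3N (5 equiv), CH2Cl2, −78 to 0 °C
Reagents that add atoms: trimethylsilyl trifluoromethanesulfonate, C[Si](C)(C)OS(=O)(=O)C(F)(F)F
Why: Soft enolisation (silyl triflate and amine) should convert the enone into the cross-conjugated 2-silyloxydiene by deprotonation at C10, its only α′ position, under conditions too weakly basic to affect the angelate; the tertiary hydroxyl is silylated at the same time, which is harmless.

Step 12
Reactants: 18 6α-angeloyloxy-4β,9-bis(trimethylsilyloxy)dauca-7,9-diene
Product: 20 6α-angeloyloxy-4β,10α-dihydroxydauc-7-en-9-one, via 10-siloxy ketone 19 (not isolated)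
Conditions: mCPBA, NaHCO3, CH2Cl2, −20 °C; then 1 M HCl, THF, 0 °C
Reagents that add atoms: 3-chloroperbenzoic acid, OOC(=O)c1cccc(Cl)c1
Why: Rubottom oxidation: the peracid should attack the electron-rich enol-ether bond C9=C10 in preference to the enoate and the C7=C8 bond, from the α face opposite the vicinal angular methyl, silyl migration gives the 10α-siloxy ketone (10S), and dilute acid removes both trimethylsilyl groups.

Step 13
Reactants: 20 6α-angeloyloxy-4β,10α-dihydroxydauc-7-en-9-one
Product: 21 C9 tosylhydrazone of 20
Conditions: TsNHNH2, pyridinium p-toluenesulfonate (cat.), EtOH, 50 °C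
Reagents that add atoms: 4-methylbenzenesulfonohydrazide, Cc1ccc(cc1)S(=O)(=O)NN
Why: Acid-catalysed hydrazone formation at the only ketone should leave the ester and the carbinol centres untouched; the C=N geometry is immaterial.

Step 14
Reactants: 21 C9 tosylhydrazone of 20
Product: 23 6α-angeloyloxydauc-8-ene-4β,10α-diol, via allylic diazene 22 (not isolated)
Conditions: catecholborane (4 equiv), CHCl3, 0 °C; then NaOAc·3H2O, reflux
Reagents that add atoms: none
Why: Reductive 1,3-transposition of an enone tosylhydrazone: catecholborane delivers hydride 1,2 to C9, acetate induces loss of sulfinate to the allylic diazene, and its retro-ene fragmentation expels N2 while transferring hydrogen to C7 and moving the double bond to C8=C9, with the C6 and C10 centres untouched.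

Step 15
Reactants: 23 6α-angeloyloxydauc-8-ene-4β,10α-diol
Product: 24 target
Conditions: VO(acac)2 (5 mol %), t-BuOOH (1.5 equiv), CH2Cl2, 0 °C to rt
Reagents that add atoms: tert-butyl hydroperoxide, CC(C)(C)OO
Why: Vanadium-catalysed hydroxyl-directed epoxidation: the C10 alkoxide binds the vanadium peroxide and should deliver oxygen to the adjacent trisubstituted C8=C9 bond on its own α face (8R,9S), while the electron-poor angelate alkene, which has no directing hydroxyl, is not oxidised.

**Compound list**

1 | 3-(4-methylphenyl)propanoic acid | Cc1ccc(CCC(=O)O)cc1 | starting material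
2 | 3-(4-methylphenyl)propanoyl chloride | Cc1ccc(CCC(=O)Cl)cc1 | intermediate
3 | (trimethylsilyl)diazomethane | C[Si](C)(C)C=[N+]=[N-] | starting material
4 | 1-diazo-4-(4-methylphenyl)butan-2-one | Cc1ccc(CCC(=O)C=[N+]=[N-])cc1 | intermediate
5 | norcaradiene ketone, not isolated (racemic; cyclopropane C1–C5–C6 fused to the cyclopentanone and to a 4-methylcyclohexa-2,4-diene, relative configuration fixed by the fusion) | O=C1CCC23C=CC(C)=CC2C13 | intermediate
6 | 6-methyl-3,8a-dihydroazulen-1(2H)-one, not isolated (racemic) | O=C1CCC2=CC=C(C)C=CC12 | intermediate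
7 | 6-methyl-3,4-dihydroazulen-1(2H)-one | O=C1CCC2=C1C=CC(C)=CC2 | intermediate
8 | (1S)-6-methyl-1,2,3,4-tetrahydroazulen-1-ol (C4 hydroxyl β) | O[C@H]1CCC2=C1C=CC(C)=CC2 | intermediate
9 | cyclopropyl carbinol: 8 with the C15 methylene bridging C1 and C5 on the β face, cis to the 4β-hydroxyl (4S,1R,5S) | O[C@H]1CC[C@@]23C[C@@]12C=CC(C)=CC3 | intermediate
10 | cyclopropyl ketone: C4 ketone of 9 (1R,5S) | O=C1CC[C@@]23C[C@@]12C=CC(C)=CC3 | intermediate
11 | (3aR,8aR)-3a,6-dimethyl-3,3a,4,8a-tetrahydroazulen-1(2H)-one (C15 β, H5 α) | O=C1CC[C@]2(C)CC=C(C)C=C[C@@H]12 | intermediate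
12 | (1R,4R,5R)-dauca-6,8-dien-4-ol (4β-OH, 5α-H) | CC(C)[C@]1(O)CC[C@]2(C)CC=C(C)C=C[C@@H]12 | intermediate
13 | 6α,9α-epidioxydauc-7-en-4β-ol, not isolated | CC(C)[C@]1(O)CC[C@]2(C)C[C@@H]3OO[C@@H](C=C3C)[C@@H]12 | intermediate
14 | 4β,6α-dihydroxydauc-7-en-9-one (1R,4R,5S,6S) | CC(C)[C@]1(O)CC[C@]2(C)CC(=O)C(C)=C[C@H](O)[C@@H]12 | intermediate
15 | angelic acid, (Z)-2-methylbut-2-enoic acid | C/C=C(/C)C(=O)O | starting material
16 | angelic 2,4,6-trichlorobenzoic anhydride, not isolated | C/C=C(/C)C(=O)OC(=O)c1c(Cl)cc(Cl)cc1Cl | intermediate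
17 | 6α-angeloyloxy-4β-hydroxydauc-7-en-9-one (1R,4R,5S,6S) | C/C=C(/C)C(=O)O[C@H]1C=C(C)C(=O)C[C@@]2(C)CC[C@@](O)(C(C)C)[C@H]12 | intermediate
18 | 6α-angeloyloxy-4β,9-bis(trimethylsilyloxy)dauca-7,9-diene | C/C=C(/C)C(=O)O[C@H]1C=C(C)C(O[Si](C)(C)C)=C[C@@]2(C)CC[C@@](O[Si](C)(C)C)(C(C)C)[C@H]12 | intermediate
19 | 6α-angeloyloxy-4β,10α-bis(trimethylsilyloxy)dauc-7-en-9-one, not isolated | C/C=C(/C)C(=O)O[C@H]1C=C(C)C(=O)[C@@H](O[Si](C)(C)C)[C@@]2(C)CC[C@@](O[Si](C)(C)C)(C(C)C)[C@H]12 | intermediate
20 | 6α-angeloyloxy-4β,10α-dihydroxydauc-7-en-9-one (1S,4R,5S,6S,10S) | C/C=C(/C)C(=O)O[C@H]1C=C(C)C(=O)[C@@H](O)[C@@]2(C)CC[C@@](O)(C(C)C)[C@H]12 | intermediate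
21 | C9 tosylhydrazone of 20 (C=N geometry not defined) | C/C=C(/C)C(=O)O[C@H]1C=C(C)C(=NNS(=O)(=O)c3ccc(C)cc3)[C@@H](O)[C@@]2(C)CC[C@@](O)(C(C)C)[C@H]12 | intermediate
22 | 6α-angeloyloxy-9-diazenyldauc-7-ene-4β,10α-diol, not isolated (C9 configuration not controlled and immaterial) | C/C=C(/C)C(=O)O[C@H]1C=C(C)C(N=N)[C@@H](O)[C@@]2(C)CC[C@@](O)(C(C)C)[C@H]12 | intermediate
23 | 6α-angeloyloxydauc-8-ene-4β,10α-diol (1S,4R,5S,6S,10R) | C/C=C(/C)C(=O)O[C@H]1CC(C)=C[C@@H](O)[C@@]2(C)CC[C@@](O)(C(C)C)[C@H]12 | intermediate
24 | 6α-angeloyloxy-8α,9α-epoxydaucane-4β,10α-diol (1S,4R,5S,6S,8R,9S,10S) | C/C=C(/C)C(=O)O[C@H]1C[C@@]2(C)O[C@H]2[C@@H](O)[C@@]2(C)CC[C@@](O)(C(C)C)[C@H]12 | target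

**Step count and weak points**

Total step count: 15. Longest linear sequence: 15 steps (1 to 24); 3 and 15 are commercial.

The three steps most likely to fail:

1. Step 9. What may go wrong: cycloaddition on the β face or ene-type hydroperoxidation, and proton removal at C6 instead of C9 in the peroxide rearrangement, which would place the ketone at C6. The fallback sets out from 12 and rejoins at 17. Buffered mCPBA epoxidation of the more substituted C8=C9 bond, from the α face opposite the angular methyl, should give the vinyl epoxide 8α,9α-epoxydauc-6-en-4β-ol F1. With Pd(PPh3)4 (a zerovalent palladium complex) in THF at 0 °C the allylic C8–O bond ionises with inversion and angelic acid 15 attacks the less substituted allyl terminus C6, again with inversion (Tsuji–Trost-type cis-1,4 opening of a diene monoepoxide). This should give 6α-angeloyloxydauc-7-ene-4β,9α-diol F2, with C6 fixed relative to C9 and the ester already in place. Dess–Martin oxidation of the allylic C9 hydroxyl then gives 17.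

2. Step 7. What may go wrong: electron transfer beyond the ring-opening stage (carbinol or pinacol formation), and protonation of the trienolate at C7 or C9 or on the β face, giving conjugated or cis-fused ketones. The fallback sets out from 10 and rejoins at 11 and replaces the reductive opening by a polar one. Iodotrimethylsilane (from Me3SiCl and NaI, MeCN, −20 °C) silylates the carbonyl and iodide opens the same exocyclic C5–C15 bond by homo-conjugate addition, giving (3aS)-3a-(iodomethyl)-6-methyl-1-(trimethylsilyloxy)-2,3,3a,4-tetrahydroazulene F3. Fluoride in the presence of acetic acid (Bu4NF, AcOH, THF, −78 °C) releases the enolate under kinetic proton control and should give the trans-fused (3aS,8aR)-3a-(iodomethyl)-6-methyl-3,3a,4,8a-tetrahydroazulen-1(2H)-one F4. Radical deiodination (Bu3SnH, 2,2'-azobis(2-methylpropionitrile), benzene, 80 °C) converts the iodomethyl group into the angular methyl and gives 11.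

3. Step 14. What may go wrong: sluggish hydride delivery to the hindered, α′-oxygenated C=N bond, or 1,4-reduction, leaving hydrazone or untransposed material. The fallback sets out from 20 and rejoins at 23 and runs the transposition through an allylic alcohol instead of a hydrazone. Silylation of the secondary C10 hydroxyl (Et3SiCl, imidazole, DMF) gives 6α-angeloyloxy-4β-hydroxy-10α-(triethylsilyloxy)dauc-7-en-9-one F5. Luche reduction (NaBH4, CeCl3·7H2O, MeOH, −40 °C) gives 6α-angeloyloxy-10α-(triethylsilyloxy)dauc-7-ene-4β,9-diol F6, whose C9 configuration is immaterial. A Mitsunobu reaction with 2-nitrobenzenesulfonylhydrazide (PPh3, diethyl azodicarboxylate, THF, −30 °C) gives the sulfonylhydrazine 6α-angeloyloxy-9-[1-(2-nitrophenylsulfonyl)hydrazinyl]-10α-(triethylsilyloxy)dauc-7-en-4β-ol F7. On warming this loses the sulfinic acid to give 6α-angeloyloxy-9-diazenyl-10α-(triethylsilyloxy)dauc-7-en-4β-ol F8, which expels N2 by the same retro-ene shift as in step 14 and gives 6α-angeloyloxy-10α-(triethylsilyloxy)dauc-8-en-4β-ol F9. HF·pyridine in THF removes the silyl group and gives 23.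

Further compounds
F1 | step 9 | 8α,9α-epoxydauc-6-en-4β-ol | CC(C)[C@]1(O)CC[C@]2(C)C[C@@H]3O[C@]3(C)C=C[C@@H]12
F2 | step 9 | 6α-angeloyloxydauc-7-ene-4β,9α-diol | C/C=C(/C)C(=O)O[C@H]1C=C(C)[C@@H](O)C[C@@]2(C)CC[C@@](O)(C(C)C)[C@H]12
F3 | step 7 | (3aS)-3a-(iodomethyl)-6-methyl-1-(trimethylsilyloxy)-2,3,3a,4-tetrahydroazulene | C[Si](C)(C)OC1=C2C=CC(C)=CC[C@@]2(CI)CC1
F4 | step 7 | (3aS,8aR)-3a-(iodomethyl)-6-methyl-3,3a,4,8a-tetrahydroazulen-1(2H)-one | O=C1CC[C@]2(CI)CC=C(C)C=C[C@@H]12
F5 | step 14 | 6α-angeloyloxy-4β-hydroxy-10α-(triethylsilyloxy)dauc-7-en-9-one | C/C=C(/C)C(=O)O[C@H]1C=C(C)C(=O)[C@@H](O[Si](CC)(CC)CC)[C@@]2(C)CC[C@@](O)(C(C)C)[C@H]12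
F6 | step 14 | 6α-angeloyloxy-10α-(triethylsilyloxy)dauc-7-ene-4β,9-diol (C9 not defined) | C/C=C(/C)C(=O)O[C@H]1C=C(C)C(O)[C@@H](O[Si](CC)(CC)CC)[C@@]2(C)CC[C@@](O)(C(C)C)[C@H]12
F7 | step 14 | 6α-angeloyloxy-9-[1-(2-nitrophenylsulfonyl)hydrazinyl]-10α-(triethylsilyloxy)dauc-7-en-4β-ol (C9 not defined) | C/C=C(/C)C(=O)O[C@H]1C=C(C)C(N(N)S(=O)(=O)c3ccccc3[N+](=O)[O-])[C@@H](O[Si](CC)(CC)CC)[C@@]2(C)CC[C@@](O)(C(C)C)[C@H]12
F8 | step 14 | 6α-angeloyloxy-9-diazenyl-10α-(triethylsilyloxy)dauc-7-en-4β-ol (C9 not defined) | C/C=C(/C)C(=O)O[C@H]1C=C(C)C(N=N)[C@@H](O[Si](CC)(CC)CC)[C@@]2(C)CC[C@@](O)(C(C)C)[C@H]12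
F9 | step 14 | 6α-angeloyloxy-10α-(triethylsilyloxy)dauc-8-en-4β-ol | C/C=C(/C)C(=O)O[C@H]1CC(C)=C[C@@H](O[Si](CC)(CC)CC)[C@@]2(C)CC[C@@](O)(C(C)C)[C@H]12
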